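In a one-step world, where the balance feeds anion to the electrophile and no other step runs, green ends with its whole 1.00 equiv of electrophile as target, and that uses one equivalent of the 1.30 equiv of free base.

| flask | acidic substrate | free base | electrophile | time | remark |
|---|---|---|---|---|---|
| ochre | 0.050 M | 1.30 equiv | 1.00 equiv (fed, over 5.0 s) | 25 s | all else is in the flask from the start; the feed brings no volume worth counting |
| amber | 0.050 M (fed, over 5.0 s) | 1.30 equiv | 1.00 equiv | 25 s | all else is in the flask from the start; the feed brings no volume worth counting |
| green | 0.050 M | 1.30 equiv | 1.00 equiv | 25 s | everything together at the start |

    acidic substrate + anion → side product (k1 = 0.049 M⁻¹ s⁻¹)
    2 free base → homo dimer (k2 = 1.7 M⁻¹ s⁻¹)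
    electrophile + anion → target (k3 = 14 M⁻¹ s⁻¹)
    acidic substrate + free base ⇌ protonated base + anion, settled at all times (K4 = 0.78)

- percentages count the acidic substrate that a species holds: one side product counts as two
- where a step has two of a species, its rate is k times that concentration squared, and two are used at each turn
- run time (ochre): 25 s

* the flask with the highest amount of target, in percent of the acidic substrate charged ("all alike" if they lie within 1.5 percentage points) (ochre / amber / green / all alike)
* final target, as a percentage of the acidic substrate charged, in ochre
* final target, as a percentage of the acidic substrate charged, in amber
* final target, as a percentage of the acidic substrate charged, in green

The real flask has a second mouth on the free base, so I keep a ledger in fractions of the charge. Each target leaves one protonated base behind and each homo dimer takes two free base. The excess over the limiting reagent, which I call the spare base and write 0.300, is what step 2 may take without lowering the target's ceiling. Every bit of base lost beyond it takes the same amount from the target's ceiling.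

That gives me one end. At the other end I take a frozen version: step 2 takes at once whatever free base the first balance leaves, and the balance then neither makes more anion nor gives base back. In green the first balance makes 0.531 of anion and leaves 0.769 of free base, so in this frozen version target ends at 0.531.

To join the ends I compare rates at the start of green, where coupling runs 3.69 times as fast as free base is lost to step 2. Held at that ratio, the homo dimer takes 0.277 of base, just inside the spare. But that ratio is a start value, and I expect it to sink as electrophile is used, the loss to pass the spare, and green to lie between 0.531 and the top end.

Amber starts with 1.30 equiv free, against 0.769 in green, so its first loss runs 2.86 times green's. Ochre starts with green's free base but receives its electrophile over 5.0 s, so its coupling starts behind green's while its loss starts level, and I rank green, then ochre, then amber.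

The forecast, holding that “Base that dimerises can no longer deprotonate the substrate”, gives green first with 78%, then ochre 74.5% and amber 71%.

The flasks give green 78.3%, ochre 74.6% and amber 71.5%, so green holds the highest target, with 21.7% of its electrophile left at 25.0 s. Left for 250 s, green has free base worth 42.2% of the acidic substrate charged held in homo dimer, which is past the spare 0.300 and puts the ledger's ceiling at 87.8%; its target stands at 87.1%. At 250 s, amber has 50.9% held the same way, so its ceiling is 79.1%, and its target stands at 78.9%.

The constants used here stand for no real mixture; the rest is arithmetic.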